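**Plan**

1. Retrosynthesis: the two phenolic acetates that mask the catechol (ring O-2 and O-3) come off last. The chain is then cut at the unfunctionalised C2–C3 bond (C1 = OCH2), which leads back to two carboxylic acids as radical precursors: 19-methylicosanoic acid and 3-[(2,3-diacetoxybenzoyl)oxy]propanoic acid.
2. Enabling feature: C2 and C3 are plain primary CH2 carbons. The ester oxygen on C1 sits β (not α) to C2, so the C2 radical is not over-oxidised to a cation. The benzene ring, once its two OH groups are acetylated, is too electron-poor to be oxidised at the anode.
3. Further cuts: the iso-acid at its C16–C17 bond (16-bromohexadecanoic acid + isopentyl Grignard); the aryl ester C–O bond (2,3-dihydroxybenzoic acid + a 3-hydroxypropanoate).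
4. Forward order: C21 iso-acid (step 1); aryl diacetate, esterification and tert-butyl cleavage (steps 2–4); chain joined by crossed Kolbe electrolysis (step 5); deacetylation (step 6). No ring is formed.
5. Stereochemistry: the target has no stereocentre (C20 carries two methyl groups), so the achiral compound as drawn is the only stereoisomer and no stereocontrol is needed.

Key step: step 5

**Route**

Step 1
Reactants: 1 16-bromohexadecanoic acid; 2 3-methylbutylmagnesium bromide (isopentylmagnesium bromide)
Product: 3 19-methylicosanoic acid
Conditions: 2 (2.6 equiv), Li2CuCl4 (3 mol%), THF, −20 °C → rt; then 1 M HCl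
Reagents that add atoms: none
Why: In this Cu-catalysed Kumada-type sp3–sp3 coupling the first equivalent of Grignard reagent masks the acid as its magnesium carboxylate, which is inert at low temperature, and the organocopper species formed from Li2CuCl4 then displaces the primary bromide, a classical entry to iso-fatty acids from ω-bromo acids.

Step 2
Reactants: 4 2,3-dihydroxybenzoic acid
Product: 5 2,3-diacetoxybenzoic acid
Conditions: Ac2O (excess), H2SO4 (cat.), 60 °C; then H2O
Reagents that add atoms: acetic anhydride, CC(=O)OC(C)=O
Why: Acid-catalysed O-acetylation of both phenols (the aspirin-type acetylation of a salicylic acid) should proceed cleanly, and the aqueous work-up hydrolyses any mixed anhydride back to the free carboxylic acid.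

Step 3
Reactants: 5 2,3-diacetoxybenzoic acid; 6 tert-butyl 3-hydroxypropanoate
Product: 8 tert-butyl 3-[(2,3-diacetoxybenzoyl)oxy]propanoate, via 2,3-diacetoxybenzoyl chloride 7 (not isolated)
Conditions: (COCl)2, DMF (cat.), CH2Cl2, 0 °C → rt; concentrate; then 6, pyridine, CH2Cl2, 0 °C → rt
Reagents that add atoms: oxalyl chloride, O=C(Cl)C(=O)Cl (its chlorine stands only in intermediate 7; no atom of it remains in 8)
Why: Acid chloride formation followed by pyridine-mediated acylation of a primary alcohol is a standard esterification, the aryl acetates and the tert-butyl ester are inert to it, and the mild base at 0 °C should not cause β-elimination of the new β-acyloxy ester.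

Step 4
Reactants: 8 tert-butyl 3-[(2,3-diacetoxybenzoyl)oxy]propanoate
Product: 9 3-[(2,3-diacetoxybenzoyl)oxy]propanoic acid
Conditions: TFA–CH2Cl2 (1:3), rt
Reagents that add atoms: none
Why: Acidolysis of the tert-butyl ester (alkyl–oxygen cleavage through the tert-butyl cation, lost as isobutene) should free the carboxylic acid while the aryl acetates and the benzoate ester, which have no such pathway, stay intact.

Step 5
Reactants: 3 19-methylicosanoic acid; 9 3-[(2,3-diacetoxybenzoyl)oxy]propanoic acid
Product: 10 20-methylhenicosyl 2,3-diacetoxybenzoate
Conditions: 3 (1 equiv), 9 (4 equiv), KOH (5 mol% of total acid), MeOH–MeCN (1:1), 40 °C; undivided cell, smooth Pt anode/Pt cathode, constant current (ca. 150 mA cm−2), stopped while the electrolyte is still weakly acidic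
Reagents that add atoms: none
Why: At the platinum anode the carboxylates of 3 and 9 are each oxidised by one electron and lose CO2, so that the 18-methylnonadecyl radical and the 2-(2,3-diacetoxybenzoyloxy)ethyl radical arise side by side at high concentration in the carboxylate layer on the electrode and combine to form the C2–C3 bond, while protons are reduced to H2 at the cathode. The closest known reaction type is the mixed (crossed) Kolbe electrolysis, the classical decarboxylative radical coupling for long-chain lipids, in which O-acylated β-hydroxy acids are established partners. No ring is closed and no stereocentre is formed. Cross-coupling over homo-coupling is statistical and is secured for the more valuable acid 3 by the fourfold excess of 9; the two symmetrical homo-coupling products differ widely in polarity from 10, so separation should be simple. Radical coupling rather than further oxidation to cations is favoured because both radicals are primary and unstabilised (the ester oxygen is β, not α, to the radical carbon, and a 1,2-acyloxy shift would be degenerate), helped by smooth Pt, high current density and a weakly acidic medium. Oxidation of the carboxylates in preference to the arene rests on the diacetate, since the ring carries an ester and two acetoxy groups in place of the free catechol and its oxidation potential should lie above that of the Kolbe process.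

Step 6
Reactants: 10 20-methylhenicosyl 2,3-diacetoxybenzoate
Product: 11 Gentiside A (20-methylhenicosyl 2,3-dihydroxybenzoate)
Conditions: pyrrolidine (3 equiv), THF, 0 °C → rt, under Ar; then 1 M HCl
Reagents that add atoms: none
Why: Chemoselective aminolysis of the two activated aryl acetates by a secondary amine should leave the far less electrophilic long-chain alkyl benzoate untouched, and the inert atmosphere with acidic work-up protects the liberated catechol from air oxidation.

**Compound list**

1 | 16-bromohexadecanoic acid | OC(=O)CCCCCCCCCCCCCCCBr | starting material
2 | 3-methylbutylmagnesium bromide (isopentylmagnesium bromide; commercial solution or from 1-bromo-3-methylbutane and Mg) | CC(C)CC[Mg]Br | starting material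
3 | 19-methylicosanoic acid | CC(C)CCCCCCCCCCCCCCCCCC(=O)O | intermediate
4 | 2,3-dihydroxybenzoic acid | OC(=O)c1cccc(O)c1O | starting material
5 | 2,3-diacetoxybenzoic acid | OC(=O)c1cccc(OC(C)=O)c1OC(C)=O | intermediate
6 | tert-butyl 3-hydroxypropanoate | CC(C)(C)OC(=O)CCO | starting material
7 | 2,3-diacetoxybenzoyl chloride | ClC(=O)c1cccc(OC(C)=O)c1OC(C)=O | intermediate (not isolated)
8 | tert-butyl 3-[(2,3-diacetoxybenzoyl)oxy]propanoate | CC(C)(C)OC(=O)CCOC(=O)c1cccc(OC(C)=O)c1OC(C)=O | intermediate
9 | 3-[(2,3-diacetoxybenzoyl)oxy]propanoic acid | OC(=O)CCOC(=O)c1cccc(OC(C)=O)c1OC(C)=O | intermediate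
10 | 20-methylhenicosyl 2,3-diacetoxybenzoate | CC(C)CCCCCCCCCCCCCCCCCCCOC(=O)c1cccc(OC(C)=O)c1OC(C)=O | intermediate
11 | Gentiside A (20-methylhenicosyl 2,3-dihydroxybenzoate) | CC(C)CCCCCCCCCCCCCCCCCCCOC(=O)c1cccc(O)c1O | target

**Summary**

Total step count: 6. Longest linear sequence: 5 steps (steps 2–6, from 4); step 1 supplies the second branch.

**Steps most likely to fail**

Step 5. Several processes may erode the electrolysis: statistical homo-coupling that consumes the C20 radical, over-oxidation of the radicals to cations (non-Kolbe products), fouling of the anode by poorly soluble long-chain products, and solvolysis of an aryl acetate followed by oxidation of the freed phenol. The fallback sets out from 3 and 9 and returns at 10. Each acid would be converted with N-hydroxyphthalimide and DIC (CH2Cl2, rt) into its redox-active ester, 1,3-dioxoisoindolin-2-yl 19-methylicosanoate F1 and 1,3-dioxoisoindolin-2-yl 3-[(2,3-diacetoxybenzoyl)oxy]propanoate F2. The two esters would then be joined by the reductive nickel-electrocatalytic doubly decarboxylative sp3–sp3 coupling (NiCl2·glyme, terpyridine ligand, AgNO3 additive, sacrificial Mg anode, RVC cathode, NMP, rt, F2 in excess). Here the C–C bond is made at nickel under cathodic conditions, so neither the arene nor the acetates see an oxidising potential. This should give 10, and the route continues with step 6.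

Step 1. The magnesium carboxylate may be too poorly soluble for complete coupling, and reduction or elimination of the bromide and Grignard homo-coupling may compete, leaving homologous fatty acids that are hard to separate. The fallback sets out from 1 and returns at 3 and replaces the sp3–sp3 coupling by olefination and hydrogenation. Heating 1 with PPh3 (MeCN, reflux) should give (15-carboxypentadecyl)triphenylphosphonium bromide F3. Double deprotonation (NaHMDS, 2.2 equiv, THF, −78 → 0 °C) and Wittig reaction with 3-methylbutanal should give (Z)-19-methylicos-16-enoic acid F4. Hydrogenation (H2, Pd/C, EtOAc) removes the double bond and gives 3.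

Step 6. The amine may also attack the long-chain ester, or the liberated catechol may be oxidised by air under the basic conditions. The fallback sets out from 10 (with 4) and returns at 11 and gives up selective deprotection altogether. Complete saponification of 10 (KOH, EtOH–H2O–THF, reflux) should give 20-methylhenicosan-1-ol F5. An Appel reaction (CBr4, PPh3, CH2Cl2) converts it into 1-bromo-20-methylhenicosane F6. Unprotected 2,3-dihydroxybenzoic acid 4 is then O-alkylated at the carboxylate only (KHCO3, DMF, 60 °C; the phenols are not deprotonated by hydrogen carbonate) to give 11 directly.

**Further compounds**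

F1 | step 5 | 1,3-dioxoisoindolin-2-yl 19-methylicosanoate | CC(C)CCCCCCCCCCCCCCCCCC(=O)ON1C(=O)c2ccccc2C1=O
F2 | step 5 | 1,3-dioxoisoindolin-2-yl 3-[(2,3-diacetoxybenzoyl)oxy]propanoate | O=C(CCOC(=O)c1cccc(OC(C)=O)c1OC(C)=O)ON1C(=O)c2ccccc2C1=O
F3 | step 1 | (15-carboxypentadecyl)triphenylphosphonium bromide | OC(=O)CCCCCCCCCCCCCCC[P+](c1ccccc1)(c1ccccc1)c1ccccc1.[Br-]
F4 | step 1 | (Z)-19-methylicos-16-enoic acid | CC(C)C/C=C\CCCCCCCCCCCCCCC(=O)O
F5 | step 6 | 20-methylhenicosan-1-ol | CC(C)CCCCCCCCCCCCCCCCCCCO
F6 | step 6 | 1-bromo-20-methylhenicosane | CC(C)CCCCCCCCCCCCCCCCCCCBr
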